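**Retrosynthetic overview**

1. Ring E is made last: Friedel–Crafts acylation of the free pyrrole C3–H of tetracycle 21 with (S)-methylsuccinic anhydride (C20 from the chiral pool), then CBS reduction and lactonisation (C18).
2. C9 and C13 are set together by one hydrogenation of the C8=C9 / C13=CH2 diene 20 from its convex face, which completes the all-cis H9–H13 array.
3. Rings B and C are closed together in the key step: N4–C5 and C9a–C9 are disconnected to the monocyclic pyrrolyl lactone 16, which carries a 5-chloropent-1-ynyl arm on C10 (gold-catalysed 6-exo-dig hydroarylation, then N-alkylation in the same flask).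
4. Enabling feature: the N4–H/C9a–H edge of pyrrole ring A is the edge common to rings B and C, and the five-carbon bridge C5–C9 of ring C ends at C9, the ring-B carbon next to C10; one C5 electrophile hanging on C10 can therefore reach C9a and then N4.
5. Precursor: ring D from a tetronic acid triflate (Suzuki coupling with a pyrrole-3-boronate, CuH cis-reduction); C10/C11 from a Marshall propargylation of ethyl glyoxylate. Ring order: A (bought), D, B + C, E.

Key step: step 11

Remark: tuberostemonine locants are used (ring A = N4, C3, C2, C1, C9a; ring B = C1, C9a, C9, C10, C11, C12; ring C = N4, C5–C9, C9a; lactone D = C11–C14; lactone E = C18–C21); the target SMILES is read as 9S,10R,11R,12S,13S,18R,20S, with H9, H10, H11, H12 and H13 all on one face.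

**Route**

Step 1
Reactants: 1 5-chloropent-1-yne; 2 N-methoxy-N-methylpropanamide
Product: 4 8-chlorooct-4-yn-3-one, via lithium 5-chloropent-1-yn-1-ide 3 (not isolated)
Conditions: n-BuLi, THF, −78 °C; then 2, −78 to 0 °C; aq. HCl
Reagents that add atoms: none
Why: Acylation of a lithium acetylide with a Weinreb amide, whose chelated tetrahedral adduct survives until the quench, so the ynone should not be attacked a second time.

Step 2
Reactants: 4 8-chlorooct-4-yn-3-one
Product: 5 (S)-8-chlorooct-4-yn-3-ol
Conditions: RuCl[(S,S)-TsDPEN](p-cymene) (cat.), i-PrOH, 25 °C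
Reagents that add atoms: none
Why: Noyori asymmetric transfer hydrogenation of an alkynyl ketone, in which the (S,S)-diamine ruthenium hydride differentiates the alkynyl from the ethyl group and should give the (S)-carbinol, the future C10.

Step 3
Reactants: 5 (S)-8-chlorooct-4-yn-3-ol
Product: 6 (S)-8-chlorooct-4-yn-3-yl methanesulfonate
Conditions: MsCl, Et3N, CH2Cl2, −20 °C
Reagents that add atoms: methanesulfonyl chloride, CS(=O)(=O)Cl
Why: O-Sulfonylation of a secondary alcohol, which leaves the C–O bond and hence the configuration untouched.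

Step 4
Reactants: 6 (S)-8-chlorooct-4-yn-3-yl methanesulfonate; 7 ethyl glyoxylate
Product: 9 ethyl (2R,3R)-8-chloro-3-ethyl-2-hydroxyoct-4-ynoate, via allenylindium reagent 8 (not isolated)
Conditions: PdCl2(dppf) (5 mol%), InI, THF–HMPA (3:1), 25 °C; aq. HCl
Reagents that add atoms: none
Why: Marshall propargylation, in which zerovalent palladium ionises the mesylate with anti SN2′ geometry, monovalent indium iodide takes over the allenyl group, and the allenylindium 8 adds to the aldehyde through a closed SE2′ transition state, so that the carbinol chirality is transferred to C10 (R, net inversion) and the new hydroxyl at C11 (R) ends up anti to the ethyl group.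

Step 5
Reactants: 9 ethyl (2R,3R)-8-chloro-3-ethyl-2-hydroxyoct-4-ynoate
Product: 10 ethyl (2R,3R)-2-acetoxy-8-chloro-3-ethyloct-4-ynoate
Conditions: Ac2O, pyridine, DMAP (cat.), CH2Cl2, 0 to 25 °C
Reagents that add atoms: acetic anhydride, CC(=O)OC(C)=O
Why: DMAP-catalysed O-acylation, which brings in C13 and C14 of ring D without touching a stereocentre.

Step 6
Reactants: 10 ethyl (2R,3R)-2-acetoxy-8-chloro-3-ethyloct-4-ynoate
Product: 11 (5R)-5-[(3R)-8-chlorooct-4-yn-3-yl]-4-hydroxyfuran-2(5H)-one
Conditions: LiN(SiMe3)2 (2.2 equiv), THF, −78 °C; aq. HCl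
Reagents that add atoms: none
Why: Dieckmann-type intramolecular Claisen condensation of the acetate enolate onto the neighbouring ethyl ester (5-exo-trig), known to give 5-substituted tetronic acids from O-acetyl α-hydroxy esters at low temperature without loss of the C11 configuration.

Step 7
Reactants: 11 (5R)-5-[(3R)-8-chlorooct-4-yn-3-yl]-4-hydroxyfuran-2(5H)-one
Product: 12 (2R)-2-[(3R)-8-chlorooct-4-yn-3-yl]-5-oxo-2,5-dihydrofuran-3-yl trifluoromethanesulfonate
Conditions: Tf2O, i-Pr2NEt, CH2Cl2, −78 °C
Reagents that add atoms: trifluoromethanesulfonic anhydride, O=S(=O)(OS(=O)(=O)C(F)(F)F)C(F)(F)F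
Why: O-Sulfonylation of the vinylogous acid gives the vinylogous acyl triflate used for cross-coupling, the hindered amine at −78 °C being too weak to enolise C11.

Step 8
Reactants: 12 the triflate of step 7; 13 1-(triisopropylsilyl)pyrrole-3-boronic acid pinacol ester
Product: 14 (5R)-5-[(3R)-8-chlorooct-4-yn-3-yl]-4-[1-(triisopropylsilyl)pyrrol-3-yl]furan-2(5H)-one
Conditions: Pd(PPh3)4 (5 mol%), K3PO4, THF–H2O (10:1), 25 °C
Reagents that add atoms: none
Why: Suzuki–Miyaura coupling of a tetronic acid triflate with a heteroaryl boronate forms the C1–C12 bond under conditions mild enough for the alkyl chloride, the alkyne and the C11–H.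

Step 9
Reactants: 14 the butenolide of step 8
Product: 15 (4S,5R)-5-[(3R)-8-chlorooct-4-yn-3-yl]-4-[1-(triisopropylsilyl)pyrrol-3-yl]dihydrofuran-2(3H)-one (4,5-cis)
Conditions: Cu(OAc)2·H2O (5 mol%), 1,2-bis(diphenylphosphino)benzene (5 mol%), (EtO)2MeSiH, t-BuOH, toluene, 0 to 25 °C
Reagents that add atoms: none
Why: Copper hydride conjugate reduction (Stryker/Lipshutz type), in which hydride should add to C12 from the face opposite the branched C11 substituent and give the cis lactone (C12 S), while the unactivated internal alkyne, the chloride and the N-silyl group stay intact.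

Step 10
Reactants: 15 the cis lactone of step 9
Product: 16 (4S,5R)-5-[(3R)-8-chlorooct-4-yn-3-yl]-4-(1H-pyrrol-3-yl)dihydrofuran-2(3H)-one
Conditions: Bu4NF, AcOH, THF, 0 °C
Reagents that add atoms: none
Why: Fluoride N-desilylation, buffered with acetic acid so that the lactone is not opened, frees N4–H and unblocks the α-carbon C9a.

Step 11
Reactants: 16 the N–H pyrrolyl lactone of step 10
Product: 18 8,9-didehydro tetracycle (rings A–D closed, C8=C9 in ring C, C13 = CH2, C3–H free; 10R,11R,12S), via bicyclic (Z)-vinylpyrrole chloride 17 (not isolated)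
Conditions: [(JohnPhos)Au(NCMe)]SbF6 (5 mol%; JohnPhos = (2-biphenylyl)di-tert-butylphosphine), toluene, 0.01 M, 25 °C; then, same flask, DMF, Cs2CO3, NaI (cat.), 60 °C
Reagents that add atoms: none
Why: The cationic monovalent gold complex activates the alkyne, the pyrrole α-carbon C9a attacks C9 anti to gold and protodeauration gives the exocyclic Z-alkene of 17 with the chloropropyl arm cis to the pyrrole; Cs2CO3 then generates the pyrrolide, whose N4 displaces the primary chloride at C5 (iodide-assisted SN2). The closest known reaction types are the gold-catalysed intramolecular hydroarylation of alkynes by pyrroles and indoles and the base-mediated N-alkylation of pyrroles by ω-haloalkyl chains, here run in sequence without isolation. Ring B closes in the 6-exo-dig mode (C–C) and ring C in the 7-exo-tet mode (C–N). No stereocentre is formed, since C9 stays trigonal until step 13; the anti-addition fixes only the alkene geometry, and C10, C11 and C12 are not at risk because C10 is propargylic, neither enolisable nor cationic, and the lactone α-carbon is still CH2 when base is present. The step needs attack by C9a and not by the β-carbon C2, exo and not 7-endo attack on the alkyne, and intramolecular N-alkylation: the α-position is the most nucleophilic pyrrole carbon, the three-atom tether C12–C11–C10 favours the six-membered exo transition state, N4 cannot reach C5 before ring B exists, and afterwards the Z-alkene holds C5 beside N4 while high dilution suppresses oligomers.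

Step 12
Reactants: 18 the tetracycle of step 11
Product: 20 13-methylene analogue of 18 (exocyclic C13=CH2 on lactone D, C8=C9 retained), via sodium formyl-enolate 19 (not isolated)
Conditions: NaH, HCO2Et, THF, EtOH (cat.), 0 to 25 °C; then (CH2O)n, THF, 60 °C
Reagents that add atoms: paraformaldehyde, as formaldehyde C=O; ethyl formate, CCOC=O (its formyl carbon is carried only by intermediate 19)
Why: Claisen formylation of the lactone α-CH2 followed by aldol addition to formaldehyde and loss of formate (deformylative α-methylenation) is a purely basic route to the α-methylene lactone that spares the electron-rich pyrrole.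

Step 13
Reactants: 20 the diene lactone of step 12
Product: 21 tetracyclic core lactone (9S,10R,11R,12S,13S; C3–H free)
Conditions: H2 (1 atm), Pd/C, EtOAc, 25 °C
Reagents that add atoms: none
Why: Heterogeneous hydrogenation (syn addition of H2) should reduce both alkenes from the face that already carries H10, H11 and H12, because the C10 ethyl group and the cis-fused lactone shield the other face of C8=C9 and the concave face of ring D shields C13, which sets C9 (S) and C13 (S) with all five ring hydrogens cis.

Step 14
Reactants: 22 (S)-2-methylsuccinic acid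
Product: 23 (S)-3-methyldihydrofuran-2,5-dione ((S)-methylsuccinic anhydride)
Conditions: AcCl, reflux; evaporation
Reagents that add atoms: none
Why: Cyclodehydration of a 1,4-diacid to its anhydride through the mixed anhydride, under acidic conditions that do not enolise the stereocentre.

Step 15
Reactants: 21 the core lactone of step 13; 23 (S)-methylsuccinic anhydride
Product: 24 (S)-2-methyl-4-oxo-4-(core-3-yl)butanoic acid (core = 21 bonded through pyrrole C3)
Conditions: AlCl3, CH2Cl2, 0 °C; aq. HCl
Reagents that add atoms: none
Why: Friedel–Crafts acylation at the only free pyrrole α-position C3, the anhydride being opened at its less hindered carbonyl (the one next to CH2) so that the methyl-bearing C20 ends up next to the carboxylic acid.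

Step 16
Reactants: 24 the keto acid of step 15
Product: 25 methyl (S)-2-methyl-4-oxo-4-(core-3-yl)butanoate
Conditions: Me3SiCHN2, MeOH–toluene, 0 °C
Reagents that add atoms: (trimethylsilyl)diazomethane, C[Si](C)(C)C=[N+]=[N-]
Why: Esterification with a diazomethane equivalent under neutral conditions protects the acid from borane without epimerising C13 or C20.

Step 17
Reactants: 25 the keto ester of step 16
Product: 27 epibisdehydroneotuberostemonine J, via hydroxy ester 26 (not isolated)
Conditions: (S)-2-methyl-CBS-oxazaborolidine (20 mol%), BH3·SMe2, THF, −20 °C; MeOH; then silica gel, CH2Cl2, 25 °C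
Reagents that add atoms: none
Why: Corey–Bakshi–Shibata reduction, in which the (S)-oxazaborolidine–borane complex treats the pyrrolyl group as the large substituent and should deliver hydride to give the (R)-carbinol at C18, whose hydroxyl then closes lactone E onto the methyl ester (5-exo-trig) with C20 untouched.

**Compound list**

1 | 5-chloropent-1-yne | C#CCCCCl | starting material
2 | N-methoxy-N-methylpropanamide | CCC(=O)N(C)OC | starting material
3 | lithium 5-chloropent-1-yn-1-ide | [Li]C#CCCCCl | intermediate (not isolated)
4 | 8-chlorooct-4-yn-3-one | CCC(=O)C#CCCCCl | intermediate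
5 | (S)-8-chlorooct-4-yn-3-ol | CC[C@H](O)C#CCCCCl | intermediate
6 | (S)-8-chlorooct-4-yn-3-yl methanesulfonate | CC[C@H](OS(C)(=O)=O)C#CCCCCl | intermediate
7 | ethyl glyoxylate | O=CC(=O)OCC | starting material
8 | allenylindium reagent, (aR)-[8-chloroocta-3,4-dien-5-yl]indium iodide methanesulfonate | ClCCCC([In](I)OS(C)(=O)=O)=[C@]=C(CC)[H] | intermediate (not isolated)
9 | ethyl (2R,3R)-8-chloro-3-ethyl-2-hydroxyoct-4-ynoate | CC[C@H](C#CCCCCl)[C@@H](O)C(=O)OCC | intermediate
10 | ethyl (2R,3R)-2-acetoxy-8-chloro-3-ethyloct-4-ynoate | CC[C@H](C#CCCCCl)[C@@H](OC(C)=O)C(=O)OCC | intermediate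
11 | (5R)-5-[(3R)-8-chlorooct-4-yn-3-yl]-4-hydroxyfuran-2(5H)-one | CC[C@H](C#CCCCCl)[C@H]1OC(=O)C=C1O | intermediate
12 | (2R)-2-[(3R)-8-chlorooct-4-yn-3-yl]-5-oxo-2,5-dihydrofuran-3-yl trifluoromethanesulfonate | CC[C@H](C#CCCCCl)[C@H]1OC(=O)C=C1OS(=O)(=O)C(F)(F)F | intermediate
13 | 1-(triisopropylsilyl)pyrrole-3-boronic acid pinacol ester | CC(C)[Si](C(C)C)(C(C)C)n1ccc(c1)B1OC(C)(C)C(C)(C)O1 | starting material
14 | (5R)-5-[(3R)-8-chlorooct-4-yn-3-yl]-4-[1-(triisopropylsilyl)pyrrol-3-yl]furan-2(5H)-one | CC[C@H](C#CCCCCl)[C@H]1OC(=O)C=C1c1ccn(c1)[Si](C(C)C)(C(C)C)C(C)C | intermediate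
15 | (4S,5R)-5-[(3R)-8-chlorooct-4-yn-3-yl]-4-[1-(triisopropylsilyl)pyrrol-3-yl]dihydrofuran-2(3H)-one | CC[C@H](C#CCCCCl)[C@H]1OC(=O)C[C@H]1c1ccn(c1)[Si](C(C)C)(C(C)C)C(C)C | intermediate
16 | (4S,5R)-5-[(3R)-8-chlorooct-4-yn-3-yl]-4-(1H-pyrrol-3-yl)dihydrofuran-2(3H)-one | CC[C@H](C#CCCCCl)[C@H]1OC(=O)C[C@H]1c1cc[nH]c1 | intermediate
17 | bicyclic (Z)-vinylpyrrole chloride (rings A, B, D; C9=C8 exocyclic, 4-chlorobutylidene cis to the pyrrole; N4–H) | CC[C@H]1[C@H]2OC(=O)C[C@H]2c2cc[nH]c2/C1=C\CCCCl | intermediate (not isolated)
18 | 8,9-didehydro tetracycle (rings A–D; C13 = CH2; 10R,11R,12S) | CC[C@H]1[C@H]2OC(=O)C[C@H]2c2ccn3c2C1=CCCC3 | intermediate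
19 | sodium formyl-enolate of 18 (13-(oxidomethylene) lactone, sodium salt) | CC[C@H]1[C@H]2OC(=O)C(=C[O-])[C@H]2c2ccn3c2C1=CCCC3.[Na+] | intermediate (not isolated)
20 | 13-methylene-8,9-didehydro tetracycle | CC[C@H]1[C@H]2OC(=O)C(=C)[C@H]2c2ccn3c2C1=CCCC3 | intermediate
21 | tetracyclic core lactone (9S,10R,11R,12S,13S; C3–H) | CC[C@H]1[C@H]2OC(=O)[C@@H](C)[C@H]2c2ccn3c2[C@H]1CCCC3 | intermediate
22 | (S)-2-methylsuccinic acid | OC(=O)C[C@H](C)C(=O)O | starting material
23 | (S)-3-methyldihydrofuran-2,5-dione | O=C1C[C@H](C)C(=O)O1 | intermediate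
24 | (S)-2-methyl-4-oxo-4-(core-3-yl)butanoic acid | CC[C@H]1[C@H]2OC(=O)[C@@H](C)[C@H]2c2cc(C(=O)C[C@H](C)C(=O)O)n3c2[C@H]1CCCC3 | intermediate
25 | methyl (S)-2-methyl-4-oxo-4-(core-3-yl)butanoate | CC[C@H]1[C@H]2OC(=O)[C@@H](C)[C@H]2c2cc(C(=O)C[C@H](C)C(=O)OC)n3c2[C@H]1CCCC3 | intermediate
26 | methyl (2S,4R)-4-hydroxy-2-methyl-4-(core-3-yl)butanoate | CC[C@H]1[C@H]2OC(=O)[C@@H](C)[C@H]2c2cc([C@H](O)C[C@H](C)C(=O)OC)n3c2[C@H]1CCCC3 | intermediate (not isolated)
27 | epibisdehydroneotuberostemonine J (9S,10R,11R,12S,13S,18R,20S) | CC[C@H]1[C@H]2OC(=O)[C@@H](C)[C@H]2c2cc([C@H]3C[C@H](C)C(=O)O3)n3c2[C@H]1CCCC3 | target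

**Step count and risks**

Total step count: 17. Longest linear sequence: 16 steps (steps 1–13 and 15–17; step 14 is a one-step side branch).

Steps most likely to fail:

- **Step 11.** What may go wrong: acid-promoted oligomerisation of the N–H 2-vinylpyrrole 17 before the base stage, and intermolecular instead of intramolecular N-alkylation. The fallback sets out from 16 and comes back at 21; it separates the two ring closures and closes ring C on a saturated chain. Compound 16 is cyclised with the same gold catalyst and 17 is isolated by filtration through basic alumina. It is hydrogenated at once (H2, Pd/C, EtOAc; hydrogen should add anti to the C10 ethyl group) to the saturated bicyclic chloride F5. N-Alkylation (NaH, DMF, 0 °C, high dilution) should give the saturated tetracycle F6. α-Methylenation as in step 12, through the sodium formyl-enolate F7, should give the methylene lactone F8, and hydrogenation from the convex face then gives 21.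

- **Step 13.** What may go wrong: palladium-induced migration of the exocyclic double bond into ring D (a butenolide that resists reduction, with loss of control at C12/C13) and incomplete facial selectivity. The fallback sets out from 20 and comes back at 21; C13 is set by conjugate hydride addition and kinetic protonation instead of hydrogenation. LiBH(s-Bu)3 in THF at −78 °C should give the lithium enolate F9. Protonation on its convex face by 2,6-di-tert-butylphenol should give the 13-methyl lactone F10 with methyl cis to C1. The remaining C8=C9 alkene alone is then hydrogenated (H2, Rh/Al2O3, EtOAc) to 21.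

- **Step 4.** What may go wrong: erosion of the anti selectivity, or partial racemisation of the allenylindium, with the small and very electrophilic glyoxylate. The fallback sets out from 1 and commercial (Z)-pent-2-en-1-ol (CC/C=C\CO) and comes back at 9; it builds C10/C11 by epoxide opening. Sharpless asymmetric epoxidation (Ti(OiPr)4, L-(+)-diethyl tartrate, t-BuOOH, CH2Cl2, −20 °C) should give the cis epoxy alcohol F1. The alkynylalane F2 (from 1 with n-BuLi, then Et2AlCl) should open it at the ethyl-bearing carbon with inversion to the diol F3. Oxidation of the primary alcohol (TEMPO, NaOCl cat., NaClO2, buffered MeCN) should give the hydroxy acid F4, and EtI/KHCO3 in DMF then gives 9.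

**Further compounds**

F1 | step 4 | [(2S,3R)-3-ethyloxiran-2-yl]methanol | CC[C@H]1O[C@H]1CO
F2 | step 4 | (5-chloropent-1-yn-1-yl)diethylalane | CC[Al](CC)C#CCCCCl
F3 | step 4 | (2R,3R)-8-chloro-3-ethyloct-4-yne-1,2-diol | CC[C@H](C#CCCCCl)[C@@H](O)CO
F4 | step 4 | (2R,3R)-8-chloro-3-ethyl-2-hydroxyoct-4-ynoic acid | CC[C@H](C#CCCCCl)[C@@H](O)C(=O)O
F5 | step 11 | saturated bicyclic chloride (rings A, B, D; 9S; 4-chlorobutyl on C9; N4–H) | CC[C@H]1[C@H]2OC(=O)C[C@H]2c2cc[nH]c2[C@H]1CCCCCl
F6 | step 11 | saturated tetracycle (rings A–D; 9S; C13 = CH2) | CC[C@H]1[C@H]2OC(=O)C[C@H]2c2ccn3c2[C@H]1CCCC3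
F7 | step 11 | sodium formyl-enolate of F6 | CC[C@H]1[C@H]2OC(=O)C(=C[O-])[C@H]2c2ccn3c2[C@H]1CCCC3.[Na+]
F8 | step 11 | 13-methylene analogue of F6 | CC[C@H]1[C@H]2OC(=O)C(=C)[C@H]2c2ccn3c2[C@H]1CCCC3
F9 | step 13 | lithium enolate of the 13-methyl lactone (C8=C9 retained) | CC[C@H]1[C@H]2OC([O-])=C(C)[C@H]2c2ccn3c2C1=CCCC3.[Li+]
F10 | step 13 | 13-methyl-8,9-didehydro tetracycle (13S) | CC[C@H]1[C@H]2OC(=O)[C@@H](C)[C@H]2c2ccn3c2C1=CCCC3
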